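## Retrosynthetic overview

1. Manuifolin E is traced back through MOM removal, Mitsunobu closure of O1–C2 and hydride opening of a lactone to an (R)-3-aryl-3,4-dihydrocoumarin.
2. The strategy rests on two latent units. O1–C8a–C4a–C4 of rings A and C is an o-quinone methide whose C4 is stabilised by O7, which lies para to C4a. C2–C3 with ring B is an arylacetic acid enolate.
3. The key disconnection cuts C3–C4 and O1–C2 of the lactone. Both bonds form in a carbene-catalysed formal [4+2] of a 2-(silyloxy)benzyl bromide (fluoride trigger) with an arylacetyl imidazole, and the catalyst sets C3.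
4. Both halves come from one aldehyde, the 4-O-prenyl ether of 2,4-dihydroxybenzaldehyde. O2 is capped first, and an aromatic Claisen rearrangement then places the 1,1-dimethylallyl group at C5. The ring B half is lengthened by one carbon with TosMIC, so the two phenols of a dihydroxyphenylacetic acid never have to be differentiated.
5. Rings A and B are bought. Ring C is closed as a lactone (step 13), opened (step 14) and closed again as the chroman ether (step 15).

Key step: step 13

Assumption: the sense of induction of the aminoindanol-derived triazolylidene for this enolate and quinone methide pair is taken by analogy. The route is written with the (5aR,10bS) salt, Cc1cc(C)c(c(C)c1)-[n+]1nc2CO[C@@H]3Cc4ccccc4[C@@H]3n2c1.F[B-](F)(F)F. If a pilot run points to the (S)-lactone, the commercial (5aS,10bR) antipode is used and nothing else changes.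

## Route

Step 1
Reactants: 1 2,4-dihydroxybenzaldehyde; 2 prenyl bromide (1-bromo-3-methylbut-2-ene)
Product: 3 2-hydroxy-4-[(3-methylbut-2-en-1-yl)oxy]benzaldehyde
Conditions: K2CO3 (1.05 equiv), 2 (1.05 equiv), acetone, 50 °C
Reagents that add atoms: none
Why: Williamson ether synthesis in which the 4-OH, para to the formyl group and the more acidic phenol, is alkylated by SN2 at the primary allylic bromide while the 2-OH stays locked in its hydrogen bond to the aldehyde, so that one equivalent of base and halide should stop at the mono ether.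

Step 2
Reactants: 3 2-hydroxy-4-[(3-methylbut-2-en-1-yl)oxy]benzaldehyde
Product: 4 2-[(tert-butyldimethylsilyl)oxy]-4-[(3-methylbut-2-en-1-yl)oxy]benzaldehyde
Conditions: TBSCl, imidazole, DMF, rt
Reagents that add atoms: tert-butyldimethylsilyl chloride, CC(C)(C)[Si](C)(C)Cl
Why: Imidazole-promoted O-silylation of a phenol, which breaks the chelate that would otherwise steer the later rearrangement towards C3 and at the same time puts the fluoride-labile trigger on the future O1.

Step 3
Reactants: 4 2-[(tert-butyldimethylsilyl)oxy]-4-[(3-methylbut-2-en-1-yl)oxy]benzaldehyde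
Product: 6 2-[(tert-butyldimethylsilyl)oxy]-4-hydroxy-5-(2-methylbut-3-en-2-yl)benzaldehyde, via ortho-dienone 5 (not isolated)
Conditions: N,N-diethylaniline (degassed), 190 °C, sealed tube, Ar
Reagents that add atoms: none
Why: Aromatic Claisen rearrangement in which the [3,3] shift turns the prenyl unit round so that its tertiary carbon bonds to the ring, C5 is preferred to C3 because C3 sits between two oxygen substituents of which one carries the bulky silyl group, dienone 5 enolises to the phenol, and the weakly basic solvent holds back acid-induced prenyl loss and cyclisation onto the new alkene.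

Step 4
Reactants: 6 2-[(tert-butyldimethylsilyl)oxy]-4-hydroxy-5-(2-methylbut-3-en-2-yl)benzaldehyde
Product: 7 2-[(tert-butyldimethylsilyl)oxy]-4-(methoxymethoxy)-5-(2-methylbut-3-en-2-yl)benzaldehyde
Conditions: MOMCl, i-Pr2NEt, CH2Cl2, 0 °C to rt
Reagents that add atoms: chloromethyl methyl ether, COCCl
Why: MOM ether formation by O-alkylation of the acidic para-formyl phenol with a small, highly reactive chloromethyl ether that can reach the oxygen next to the tertiary alkyl group, while the hindered amine base leaves the aryl silyl ether in place.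

Step 5
Reactants: 7 2-[(tert-butyldimethylsilyl)oxy]-4-(methoxymethoxy)-5-(2-methylbut-3-en-2-yl)benzaldehyde
Product: 8 {2-[(tert-butyldimethylsilyl)oxy]-4-(methoxymethoxy)-5-(2-methylbut-3-en-2-yl)phenyl}methanol
Conditions: i-Bu2AlH, CH2Cl2, −78 °C; aq. potassium sodium tartrate
Reagents that add atoms: none
Why: Hydride reduction of the aldehyde with a neutral aluminium hydride, chosen because the aluminium alkoxide formed at low temperature should not take the silyl group over from O1 as a free alkoxide might, and because acetal, silyl ether and alkene are inert to it.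

Step 6
Reactants: 8 {2-[(tert-butyldimethylsilyl)oxy]-4-(methoxymethoxy)-5-(2-methylbut-3-en-2-yl)phenyl}methanol
Product: 9 tert-butyl[2-(bromomethyl)-5-(methoxymethoxy)-4-(2-methylbut-3-en-2-yl)phenoxy]dimethylsilane (ring A benzyl bromide)
Conditions: CBr4, PPh3 (1.05 equiv, added last), 2,6-lutidine (0.2 equiv), CH2Cl2, −20 to 0 °C
Reagents that add atoms: carbon tetrabromide, BrC(Br)(Br)Br
Why: Appel reaction, in which activation of the benzylic alcohol and SN2 displacement by bromide run under essentially neutral conditions so that MOM and silyl ethers survive, PPh3 is kept from excess to avoid quaternisation, and the donor-activated bromide is passed quickly through Et3N-washed silica and used the same day.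

Step 7
Reactants: 3 2-hydroxy-4-[(3-methylbut-2-en-1-yl)oxy]benzaldehyde
Product: 10 2-(methoxymethoxy)-4-[(3-methylbut-2-en-1-yl)oxy]benzaldehyde
Conditions: MOMCl (excess), i-Pr2NEt, CH2Cl2, 0 °C to rt
Reagents that add atoms: chloromethyl methyl ether, COCCl
Why: MOM ether formation on the chelated 2-OH, which gives a fluoride-stable acetal on the future O2' (an oxygen that must stay masked in the key step) and removes the chelate before the rearrangement.

Step 8
Reactants: 10 2-(methoxymethoxy)-4-[(3-methylbut-2-en-1-yl)oxy]benzaldehyde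
Product: 12 4-hydroxy-2-(methoxymethoxy)-5-(2-methylbut-3-en-2-yl)benzaldehyde, via ortho-dienone 11 (not isolated)
Conditions: N,N-diethylaniline (degassed), 190 °C, sealed tube, Ar
Reagents that add atoms: none
Why: Aromatic Claisen rearrangement on the same logic as step 3, with inversion of the prenyl unit, migration to the open C5 (para to the 2-alkoxy donor) rather than to C3 between two oxygens, enolisation of dienone 11, and aryl MOM ethers being a group that stands such thermal conditions in amine solvent.

Step 9
Reactants: 12 4-hydroxy-2-(methoxymethoxy)-5-(2-methylbut-3-en-2-yl)benzaldehyde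
Product: 13 2,4-bis(methoxymethoxy)-5-(2-methylbut-3-en-2-yl)benzaldehyde
Conditions: MOMCl, i-Pr2NEt, CH2Cl2, 0 °C to rt
Reagents that add atoms: chloromethyl methyl ether, COCCl
Why: MOM ether formation on the acidic 4-OH as in step 4, which leaves ring B with only base-stable and fluoride-stable groups.

Step 10
Reactants: 13 2,4-bis(methoxymethoxy)-5-(2-methylbut-3-en-2-yl)benzaldehyde
Product: 15 [2,4-bis(methoxymethoxy)-5-(2-methylbut-3-en-2-yl)phenyl]acetonitrile, via vinyl formamide 14 (not isolated)
Conditions: TosMIC, KOt-Bu (2.2 equiv), DME, −40 °C; then MeOH, reflux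
Reagents that add atoms: p-toluenesulfonylmethyl isocyanide (TosMIC), [C-]#[N+]CS(=O)(=O)c1ccc(C)cc1
Why: Van Leusen reductive cyanation, in which the TosMIC anion adds to the non-enolisable aldehyde, the adduct collapses at low temperature to vinyl formamide 14 rather than aromatising, and methanolysis of the formyl group with loss of sulfinate gives the nitrile one carbon longer under basic conditions that acetals and alkene tolerate.

Step 11
Reactants: 15 [2,4-bis(methoxymethoxy)-5-(2-methylbut-3-en-2-yl)phenyl]acetonitrile
Product: 17 [2,4-bis(methoxymethoxy)-5-(2-methylbut-3-en-2-yl)phenyl]acetic acid, via potassium carboxylate 16 (not isolated)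
Conditions: KOH, EtOH/H2O, reflux; then 1 M HCl, 0 °C, to pH 3–4
Reagents that add atoms: potassium hydroxide, [K+].[OH-]; water, O
Why: Base hydrolysis of a nitrile, which can be run at reflux because MOM acetals are base-stable and the quaternary allylic carbon leaves the alkene no position to migrate to, while brief cold acidification to a mild pH spares the acetals.

Step 12
Reactants: 17 [2,4-bis(methoxymethoxy)-5-(2-methylbut-3-en-2-yl)phenyl]acetic acid
Product: 18 2-[2,4-bis(methoxymethoxy)-5-(2-methylbut-3-en-2-yl)phenyl]-1-(1H-imidazol-1-yl)ethan-1-one (ring B acyl imidazole)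
Conditions: CDI (1.1 equiv), CH2Cl2, rt; cold water wash
Reagents that add atoms: 1,1'-carbonyldiimidazole, O=C(n1ccnc1)n1ccnc1
Why: Carboxyl activation with CDI, driven by loss of CO2, should give the isolable N-acyl imidazole without acid or strong base.

Step 13
Reactants: 9 ring A benzyl bromide; 18 ring B acyl imidazole
Product: 21 (3R)-3-[2,4-bis(methoxymethoxy)-5-(2-methylbut-3-en-2-yl)phenyl]-7-(methoxymethoxy)-6-(2-methylbut-3-en-2-yl)-3,4-dihydro-2H-chromen-2-one, via o-quinone methide 19 (not isolated), via azolium enolate 20 (not isolated)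
Conditions: (5aR,10bS)-2-mesityl-5a,10b-dihydro-4H,6H-indeno[2,1-b][1,2,4]triazolo[4,3-d][1,4]oxazin-2-ium tetrafluoroborate (15 mol %), CsF, 18-crown-6, THF, −20 °C, slow addition of 9; cold pH 6 buffer
Reagents that add atoms: none
Why: Fluoride from CsF/18-crown-6 cleaves the Si–O1 bond of 9 and the phenoxide expels bromide in a 1,4-elimination to give o-quinone methide 19, a step made easy by O7 para to C4a, while the triazolylidene displaces imidazole from 18 and the acyl azolium loses its doubly activated benzylic proton to give the (Z)-azolium enolate 20. C3 of 20 adds to the unsubstituted exocyclic C4 of 19, which restores the aromaticity of ring A, and the O1 phenoxide then attacks the acyl azolium carbon C2 in a 6-exo-trig lactonisation that closes ring C and frees the carbene. The closest known reaction type is the carbene/fluoride dual Lewis base formal [4+2] annulation of acyl-imidazole-derived azolium enolates with o-quinone methides made in situ from 2-(silyloxy)benzyl bromides, which gives enantioenriched 3-substituted dihydrocoumarins. C3 is the only new stereocentre and is set by the catalyst alone, since the fused indane blocks one face of the planar enolate and 19 is taken up from the open face, and the unsubstituted C4 raises no diastereoselectivity issue. The step needs capture of 19 by 20 to outrun self-condensation of 19 and uncatalysed enolisation of 18, which is served by slow addition of 9, by the reversibility of heteroatom additions to this donor-stabilised quinone methide, and by the fluoride-inert MOM group on O2' that stops ring B from lactonising onto its own acyl group. The C3–H of 21 is acidic, so the run is kept cold, stopped at full conversion and taken straight into step 14.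

Step 14
Reactants: 21 (R)-dihydrocoumarin
Product: 22 (2R)-2-[2,4-bis(methoxymethoxy)-5-(2-methylbut-3-en-2-yl)phenyl]-3-[2-hydroxy-4-(methoxymethoxy)-5-(2-methylbut-3-en-2-yl)phenyl]propan-1-ol
Conditions: LiAlH4 (excess), THF, −78 to 0 °C, 21 added to the hydride; aq. potassium sodium tartrate
Reagents that add atoms: none
Why: Hydride reduction of an aryl lactone to phenol and primary alcohol, in which inverse addition to excess hydride at low temperature should make both hydride deliveries to C2 faster than deprotonation at C3, after which the centre is no longer acidic and keeps its (R) configuration.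

Step 15
Reactants: 22 (R)-phenol-alcohol
Product: 23 (3R)-3-[2,4-bis(methoxymethoxy)-5-(2-methylbut-3-en-2-yl)phenyl]-7-(methoxymethoxy)-6-(2-methylbut-3-en-2-yl)-3,4-dihydro-2H-chromene
Conditions: PPh3, DIAD, THF (0.02 M), 0 °C to rt
Reagents that add atoms: none
Why: Intramolecular Mitsunobu etherification, in which the activated primary alcohol is displaced by the only free phenol, O1 of ring A, in a 6-exo-tet closure of ring C at the non-stereogenic C2, so that C3 is not touched.

Step 16
Reactants: 23 tris-MOM isoflavan
Product: 24 manuifolin E, 4-[(3R)-7-hydroxy-6-(2-methylbut-3-en-2-yl)-3,4-dihydro-2H-chromen-3-yl]-6-(2-methylbut-3-en-2-yl)benzene-1,3-diol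
Conditions: HCl (0.5 M, catalytic amount relative to solvent), MeOH, 40 °C
Reagents that add atoms: none
Why: Acid-catalysed acetal exchange with methanol removes the three MOM groups, and because the monosubstituted alkenes on quaternary carbons protonate far more slowly than a prenyl group would, mild acid at moderate temperature should free the phenols without ring closure onto the alkenes and without effect on C3.

## Compound list

1 | 2,4-dihydroxybenzaldehyde | O=Cc1ccc(O)cc1O | starting material
2 | prenyl bromide | CC(C)=CCBr | starting material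
3 | 2-hydroxy-4-[(3-methylbut-2-en-1-yl)oxy]benzaldehyde | O=Cc1ccc(OCC=C(C)C)cc1O | intermediate
4 | 2-[(tert-butyldimethylsilyl)oxy]-4-[(3-methylbut-2-en-1-yl)oxy]benzaldehyde | O=Cc1ccc(OCC=C(C)C)cc1O[Si](C)(C)C(C)(C)C | intermediate
5 | 6-[(tert-butyldimethylsilyl)oxy]-3-(2-methylbut-3-en-2-yl)-4-oxocyclohexa-1,5-diene-1-carbaldehyde (racemic ortho-dienone, not isolated) | O=CC1=CC(C(C)(C)C=C)C(=O)C=C1O[Si](C)(C)C(C)(C)C | intermediate
6 | 2-[(tert-butyldimethylsilyl)oxy]-4-hydroxy-5-(2-methylbut-3-en-2-yl)benzaldehyde | O=Cc1cc(C(C)(C)C=C)c(O)cc1O[Si](C)(C)C(C)(C)C | intermediate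
7 | 2-[(tert-butyldimethylsilyl)oxy]-4-(methoxymethoxy)-5-(2-methylbut-3-en-2-yl)benzaldehyde | O=Cc1cc(C(C)(C)C=C)c(OCOC)cc1O[Si](C)(C)C(C)(C)C | intermediate
8 | {2-[(tert-butyldimethylsilyl)oxy]-4-(methoxymethoxy)-5-(2-methylbut-3-en-2-yl)phenyl}methanol | OCc1cc(C(C)(C)C=C)c(OCOC)cc1O[Si](C)(C)C(C)(C)C | intermediate
9 | tert-butyl[2-(bromomethyl)-5-(methoxymethoxy)-4-(2-methylbut-3-en-2-yl)phenoxy]dimethylsilane | C=CC(C)(C)c1cc(CBr)c(O[Si](C)(C)C(C)(C)C)cc1OCOC | intermediate
10 | 2-(methoxymethoxy)-4-[(3-methylbut-2-en-1-yl)oxy]benzaldehyde | O=Cc1ccc(OCC=C(C)C)cc1OCOC | intermediate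
11 | 6-(methoxymethoxy)-3-(2-methylbut-3-en-2-yl)-4-oxocyclohexa-1,5-diene-1-carbaldehyde (racemic ortho-dienone, not isolated) | O=CC1=CC(C(C)(C)C=C)C(=O)C=C1OCOC | intermediate
12 | 4-hydroxy-2-(methoxymethoxy)-5-(2-methylbut-3-en-2-yl)benzaldehyde | O=Cc1cc(C(C)(C)C=C)c(O)cc1OCOC | intermediate
13 | 2,4-bis(methoxymethoxy)-5-(2-methylbut-3-en-2-yl)benzaldehyde | O=Cc1cc(C(C)(C)C=C)c(OCOC)cc1OCOC | intermediate
14 | N-{2-[2,4-bis(methoxymethoxy)-5-(2-methylbut-3-en-2-yl)phenyl]-1-(4-methylbenzenesulfonyl)ethenyl}formamide (not isolated) | O=CNC(=Cc1cc(C(C)(C)C=C)c(OCOC)cc1OCOC)S(=O)(=O)c1ccc(C)cc1 | intermediate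
15 | [2,4-bis(methoxymethoxy)-5-(2-methylbut-3-en-2-yl)phenyl]acetonitrile | N#CCc1cc(C(C)(C)C=C)c(OCOC)cc1OCOC | intermediate
16 | potassium [2,4-bis(methoxymethoxy)-5-(2-methylbut-3-en-2-yl)phenyl]acetate (not isolated) | [K+].[O-]C(=O)Cc1cc(C(C)(C)C=C)c(OCOC)cc1OCOC | intermediate
17 | [2,4-bis(methoxymethoxy)-5-(2-methylbut-3-en-2-yl)phenyl]acetic acid | OC(=O)Cc1cc(C(C)(C)C=C)c(OCOC)cc1OCOC | intermediate
18 | 2-[2,4-bis(methoxymethoxy)-5-(2-methylbut-3-en-2-yl)phenyl]-1-(1H-imidazol-1-yl)ethan-1-one | O=C(Cc1cc(C(C)(C)C=C)c(OCOC)cc1OCOC)n1ccnc1 | intermediate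
19 | 3-(methoxymethoxy)-4-(2-methylbut-3-en-2-yl)-6-methylidenecyclohexa-2,4-dien-1-one (o-quinone methide, not isolated) | C=C1C=C(C(C)(C)C=C)C(OCOC)=CC1=O | intermediate
20 | (Z)-azolium enolate of the ring B acyl group on the (5aR,10bS)-N-mesityl aminoindanol triazolylidene (zwitterion, not isolated) | Cc1cc(C)c(c(C)c1)-[n+]1nc2CO[C@@H]3Cc4ccccc4[C@@H]3n2c1/C([O-])=C/c1cc(C(C)(C)C=C)c(OCOC)cc1OCOC | intermediate
21 | (3R)-3-[2,4-bis(methoxymethoxy)-5-(2-methylbut-3-en-2-yl)phenyl]-7-(methoxymethoxy)-6-(2-methylbut-3-en-2-yl)-3,4-dihydro-2H-chromen-2-one | C=CC(C)(C)c1cc2c(cc1OCOC)OC(=O)[C@@H](c1cc(C(C)(C)C=C)c(OCOC)cc1OCOC)C2 | intermediate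
22 | (2R)-2-[2,4-bis(methoxymethoxy)-5-(2-methylbut-3-en-2-yl)phenyl]-3-[2-hydroxy-4-(methoxymethoxy)-5-(2-methylbut-3-en-2-yl)phenyl]propan-1-ol | OC[C@@H](c1cc(C(C)(C)C=C)c(OCOC)cc1OCOC)Cc1cc(C(C)(C)C=C)c(OCOC)cc1O | intermediate
23 | (3R)-3-[2,4-bis(methoxymethoxy)-5-(2-methylbut-3-en-2-yl)phenyl]-7-(methoxymethoxy)-6-(2-methylbut-3-en-2-yl)-3,4-dihydro-2H-chromene | C=CC(C)(C)c1cc2c(cc1OCOC)OC[C@@H](c1cc(C(C)(C)C=C)c(OCOC)cc1OCOC)C2 | intermediate
24 | manuifolin E, (3R) | C=CC(C)(C)c1cc2c(cc1O)OC[C@@H](c1cc(C(C)(C)C=C)c(O)cc1O)C2 | target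

## Step count and risks

Total step count: 16.
Longest linear sequence: 11 steps (1, 7, 8, 9, 10, 11, 12, 13, 14, 15, 16). The ring A branch (steps 2–6) joins at step 13.

Three steps most likely to fail:

1. **Step 13.**
   - What may go wrong: the enantiomeric purity may erode in two ways. Fluoride or imidazolide may enolise the acidic arylacetyl imidazole directly and open a racemic pathway. The finished lactone may also epimerise at its benzylic alpha position before it is reduced. In addition, the quinone methide may oligomerise faster than it is captured.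
   - Fallback: an Evans asymmetric alkylation forms the same C3–C4 bond. It sets out from acid 17 and bromide 9 and comes back to the route at 22.
   - Acid 17 is activated with PivCl/Et3N (THF, −20 °C) as the mixed pivalic anhydride F1. This acylates (R)-4-benzyloxazolidin-2-one in the presence of LiCl to give the imide F2.
   - The sodium (Z)-enolate of that imide (NaN(SiMe3)2, THF, −78 °C) is benzylated by 9 from the face opposite the benzyl group of the auxiliary, which should give the (2R)-configured benzylated imide F3.
   - LiBH4 (THF/MeOH, 0 °C) removes the auxiliary reductively to give the silyl-protected primary alcohol F4. n-Bu4NF buffered with AcOH then frees the phenol to give 22.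

2. **Step 3.** The same reaction in step 8 runs without the silyl ether and is judged safer.
   - What may go wrong: silyl transfer between phenols at 190 °C, loss of the prenyl group by elimination, partial migration to C3, and follow-up isomerisation or ring closure of the first-formed phenol onto its alkene.
   - Fallback: the carbon–carbon bond is made by cross-coupling instead of by a sigmatropic shift. It sets out from 1 and comes back at 7.
   - Aldehyde 1 is brominated (Br2, AcOH, rt) at C5, para to the 2-OH and ortho to the 4-OH, to give 5-bromo-2,4-dihydroxybenzaldehyde F5.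
   - The non-chelated 4-OH is capped (MOMCl, i-Pr2NEt, CH2Cl2) to give the bromo MOM ether F6.
   - A γ-selective Suzuki–Miyaura coupling follows with commercial prenylboronic acid pinacol ester (Pd(OAc)2, bulky biaryl monophosphine, aq. K3PO4, THF, 40 °C). Allyl transposition puts the tertiary carbon on the ring and gives the reverse-prenylated salicylaldehyde F7.
   - Silylation as in step 2 gives 7.

3. **Step 6.**
   - What may go wrong: the doubly donor-activated benzylic C–Br bond may ionise during formation or isolation, which leads to self-alkylation, hydrolysis, quaternisation of PPh3, or acetal loss through traces of HBr.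
   - Fallback: a storable benzylic ester replaces the halide as quinone methide source. It sets out from 8 and comes back at 19 inside step 13.
   - Alcohol 8 is acetylated (Ac2O, pyridine, catalytic DMAP, CH2Cl2, 0 °C) to the benzylic acetate F8, which should stand chromatography and storage.
   - Under the conditions of step 13, fluoride removes the silyl group and the phenoxide expels acetate. This is a known entry to o-quinone methides and is helped here by O7, so 19 forms and the annulation proceeds as written.

## Further compounds

F1 | step 13 | [2,4-bis(methoxymethoxy)-5-(2-methylbut-3-en-2-yl)phenyl]acetic pivalic anhydride | CC(C)(C)C(=O)OC(=O)Cc1cc(C(C)(C)C=C)c(OCOC)cc1OCOC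
F2 | step 13 | (4R)-4-benzyl-3-{[2,4-bis(methoxymethoxy)-5-(2-methylbut-3-en-2-yl)phenyl]acetyl}-1,3-oxazolidin-2-one | O=C(Cc1cc(C(C)(C)C=C)c(OCOC)cc1OCOC)N1C(=O)OC[C@H]1Cc1ccccc1
F3 | step 13 | (4R)-4-benzyl-3-{(2R)-2-[2,4-bis(methoxymethoxy)-5-(2-methylbut-3-en-2-yl)phenyl]-3-[2-(tert-butyldimethylsilyloxy)-4-(methoxymethoxy)-5-(2-methylbut-3-en-2-yl)phenyl]propanoyl}-1,3-oxazolidin-2-one | O=C([C@@H](c1cc(C(C)(C)C=C)c(OCOC)cc1OCOC)Cc1cc(C(C)(C)C=C)c(OCOC)cc1O[Si](C)(C)C(C)(C)C)N1C(=O)OC[C@H]1Cc1ccccc1
F4 | step 13 | (2R)-2-[2,4-bis(methoxymethoxy)-5-(2-methylbut-3-en-2-yl)phenyl]-3-[2-(tert-butyldimethylsilyloxy)-4-(methoxymethoxy)-5-(2-methylbut-3-en-2-yl)phenyl]propan-1-ol | OC[C@@H](c1cc(C(C)(C)C=C)c(OCOC)cc1OCOC)Cc1cc(C(C)(C)C=C)c(OCOC)cc1O[Si](C)(C)C(C)(C)C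
F5 | step 3 | 5-bromo-2,4-dihydroxybenzaldehyde | O=Cc1cc(Br)c(O)cc1O
F6 | step 3 | 5-bromo-2-hydroxy-4-(methoxymethoxy)benzaldehyde | O=Cc1cc(Br)c(OCOC)cc1O
F7 | step 3 | 2-hydroxy-4-(methoxymethoxy)-5-(2-methylbut-3-en-2-yl)benzaldehyde | O=Cc1cc(C(C)(C)C=C)c(OCOC)cc1O
F8 | step 6 | 2-[(tert-butyldimethylsilyl)oxy]-4-(methoxymethoxy)-5-(2-methylbut-3-en-2-yl)benzyl acetate | CC(=O)OCc1cc(C(C)(C)C=C)c(OCOC)cc1O[Si](C)(C)C(C)(C)C
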